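## Structural features

The target is a C20 diterpenoid diacetate on a bicyclo[7.2.0]undecane: a cyclobutane (C1, C9, C10, C11) trans-fused along C1–C9 to a nine-membered carbocycle (C1–C9). The large ring carries a trans-configured C4–C5 epoxide (methyl on C4) and an exocyclic methylene on C8. The quaternary cyclobutane carbon C11 carries a methyl group and a five-carbon chain C1'–C5' with a secondary acetate at C1' and a (Z)-trisubstituted alkene that ends in a primary allylic acetate. Four stereocentres are contiguous (C9–C1–C11–C1'), C11 being quaternary and distinguished only by methyl versus side chain, while C4 and C5 lie across the ring. Sensitive functions are the epoxide and the strained medium ring (acid triggers transannular cyclisation), the 1,1-disubstituted alkene, the allylic acetate (ionisation, migration) and both esters (base). The difficulty is threefold: the fully substituted cyclobutane with C1, C9 and C11 in the correct relative and absolute sense, the strained nine-membered ring with its E-derived epoxide, and the C1' carbinol next to a quaternary carbon together with the Z-alkene. The key step uses the fact that C9 bears the carbonyl-level carbon C8 and is flanked inside the four-membered ring by the unsubstituted C10. This is the pattern left when a cyclopentanone expels its carbonyl carbon from the ring: C8 was the ring ketone and C10 its α-methylene.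

## Logic of the disconnections

**38 ⇒ 37.** The two acetate C–O bonds are cut. This defers the ionisable allylic acetate to the last step and leaves a diol. The forward acetylation must reach the neopentyl-type C1' hydroxyl without opening the epoxide.

**37 ⇒ 36.** The two hydroxyls are reconnected through a carbonyl at C5', so the Z-enediol is read as a reduced six-membered unsaturated lactone. The ring stores the Z geometry, so no stereoselective olefination is needed. The forward reduction must be 1,2-selective and spare the epoxide.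

**36 ⇒ 32 + 34.** C1'–C2' and the lactone C–O bond are cut. Five side-chain carbons come from a tiglate unit and the core is reduced to an aldehyde on C11. The forward step must attack a hindered aldehyde through the γ-carbon of the dienolate and choose one face at C1'.

**32 ⇒ 31 ⇒ 30 ⇒ 29.** After redox and protecting-group adjustment at C1', the two epoxide C–O bonds at C4 and C5 are cut. This gives a diene whose only strained, electron-rich double bond is C4=C5. The forward epoxidation must select that alkene over the C8 methylene and attack its outer face.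

**29 ⇒ 28.** The C8=CH2 bond is cut to a ketone, so C8 becomes a carbonyl carbon, which is what the key step can supply. The forward olefination must cope with a hindered, enolisable ketone next to C9.

**28 ⇒ 27 ⇒ 25.** The ketone is taken back to the carbinol and C5–C6 is cut. The nine-membered ring opens to a cyclobutane with two arms, an (E)-alkenyl iodide and a vinyl carbinol. The forward closure must outrun oligomerisation and keep the E geometry.

**25 ⇒ 24 ⇒ 23 ⇒ 21 ⇒ 20.** C7–C8 (vinyl addition) and then C4–CH3 and C5–I (methylmetalation of an alkyne) are cut, with redox changes at C8. Both arms collapse to an ester and a terminal alkyne on the cyclobutane. The forward carbometalation must be regioselective and syn.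

**20 ⇒ 16.** The C9–C10 bond is cut and C8 is reinserted between C9 and C10. The strained trisubstituted cyclobutane becomes an ordinary cyclopentanone on which C1 and C11 can be set by conjugate addition. The forward step needs the diazo group on C9 only and a means of steering C9.

**16 ⇒ 15 ⇒ 13 ⇒ 10 + 11.** The diazo unit on C9 is removed by way of an activating acyl group back to the enol ether, and C1–C2 is cut. This leaves a 4,4-disubstituted cyclopentenone and a homopropargyl nucleophile. The forward addition must come anti to the silyloxymethyl group, and its enolate must be captured without equilibration.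

**10 ⇒ 9 ⇒ 8 ⇒ 7 ⇒ 6 ⇒ 5 ⇒ 4.** The ring double bond is removed and the C1' oxygen is traced back to a vinyl group. The result is a simple 3,3-disubstituted cyclopentanone. Forward, desaturation can only occur away from the quaternary carbon, and the primary hydroxyl must be silylated selectively.

**4 ⇒ 2 + 1 (through 3).** The C11–C1' bond is cut. The quaternary stereocentre is reduced to the β-carbon of a commercial enone. The forward conjugate addition must be enantioselective at a fully substituted carbon.

## Other disconnections considered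

**Alternative 1:** The cut is C1'–C2' together with the lactone C–O bond. Aldehyde 32 and silyl dienolate 34 would be joined by a copper-catalysed vinylogous Mukaiyama aldol addition whose alkoxide closes onto the ester to give dihydropyranone A1.
- In its favour: one operation would create the C1' stereocentre under catalyst control, store the Z-alkene as a ring and bring both oxygen termini to the right oxidation level after reduction.
- Against it here: it must act on the complete, epoxide-bearing core and on a neopentyl aldehyde, and it says nothing about how the 4/9 core is made.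
- Comparison: A1 is identical with 36, so the chosen plan already contains this disconnection (step 23). On the side chain the alternative is therefore the equal of the chosen plan by construction. Mechanistically it is the milder process (closed-shell, catalytic, room temperature, against a photochemical rearrangement), which is a point in its favour. As the organising step of the whole synthesis it is structurally weaker, because the trisubstituted cyclobutane remains unsolved. On step economy the two are complementary and do not compete.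

**Alternative 2:** The cut is C5–C6. The open-chain precursor A3, with a terminal vinyl group on the C8 silyl ether and an (E)-alkenyl iodide, would be hydroborated and the alkylborane coupled intramolecularly to give the bicyclic cyclononene A2.
- In its favour: the E geometry is preset by carbometalation, the most strained ring would be closed by a tolerant sp3–sp2 coupling, and no stereocentre is at risk.
- Against it here: the closure needs high dilution, presupposes a cyclobutane that already carries C1, C9 and C11, and the triethylsilyl ether costs a protection and a deprotection.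
- Comparison: the chosen plan uses the same ring closure at step 16 on the unprotected carbinol 25 (giving 27 instead of A2), which should save two steps; mechanistically the two are identical. In strategic weight the alternative is at least the equal of the ring contraction, since the nine-membered ring is arguably the harder ring to close. It creates no stereocentre, however, whereas the contraction delivers the stereodefined cyclobutane on which this closure depends.

**Alternative 3:** The cut is C10–C11 in a cyclobutanone. The cyclopropanol carbonate A5 would be ionised by zerovalent palladium bearing a chiral ligand, and a cyclopropane bond would shift to the methyl-bearing allyl terminus to give cyclobutanone A4 with C11 set.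
- In its favour: the quaternary centre and the four-membered ring would arise together, catalytically and enantioselectively, from an achiral precursor in a few steps, and the vinyl group already holds C1' and C2'. On early step economy and on direct absolute control at C11 this alternative is the better of the two, since the chosen plan needs ten steps to reach 16.
- Against it here: A4 has its carbonyl at C1 and nothing at C9. The C2–C5 chain and C8 would have to be attached trans to each other, with the C1 substituent on the methyl side, by cyclobutanone enolate chemistry and conversion of C=O into a C–C bond. The facial bias available is only methyl against vinyl, smaller than methyl against silyloxymethyl. The vinyl group would also have to be changed before the other alkenes appear.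
- Comparison: mechanistically both plans rest on a 1,2-alkyl shift to an electron-poor carbon (an allyl–palladium terminus against a diazo carbon), one expanding a three-membered ring and the other contracting a five-membered ring. The contraction carries two stereocentres set on an unstrained ring into the cyclobutane, the expansion only one. Overall step count would probably be no lower.

Key step: step 11

Remark 1: atom labels C1–C11 and C1'–C5' follow the bicyclo[7.2.0]undecane numbering of 38 throughout, also in monocyclic precursors. C8 is the ring carbon that carries the methylene group; the methylene carbon itself enters only in step 18.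

Remark 2: a trans ester equilibrated with methoxide in methanol cannot keep an alkynyl trimethylsilyl group. The silylated trans ester 19 is therefore a transient, and the isolated product of the key step is the terminal alkyne 20.

Remark 3: in the ligand-controlled steps 1 and 23 the ligand antipode is defined by the product configuration it must deliver.

## Route

**Step 1**
Reactants: 1 ethynyltrimethylsilane; 2 3-methylcyclopent-2-en-1-one
Product: 4 (3R)-3-methyl-3-[1-(trimethylsilyl)ethenyl]cyclopentan-1-one, via alkenylalane 3 (not isolated)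
Conditions: 1, iBu2AlH, hexanes/THF, 55 °C; then 2, CuCl2·2H2O (5 mol %), chiral sulfonate-bearing NHC–Ag complex (from the imidazolinium sulfonate and Ag2O, 2.5 mol %), THF, −78 → 4 °C; aq. KNaC4H4O6
Reagents that add atoms: none
Why: α-Selective hydroalumination gives the 1-silylvinylalane, which a chiral NHC–copper complex transfers to the β-carbon of the enone (catalytic enantioselective conjugate addition forming a quaternary centre); the ligand shields one enone face and so sets C11 (3R in 4). Silyl-substituted alkenylalanes with 3-methylcycloalkenones are an established substrate pair for this reaction.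

**Step 2**
Reactants: 4 (3R)-3-methyl-3-[1-(trimethylsilyl)ethenyl]cyclopentan-1-one
Product: 5 (3R)-3-ethenyl-3-methylcyclopentan-1-one
Conditions: CF3CO2H, CH2Cl2, 0 °C → rt
Reagents that add atoms: none
Why: Acid-mediated protodesilylation of the alkenylsilane (electrophilic substitution at the silicon-bearing carbon) leaves a plain vinyl group; the quaternary centre is not involved, and the volatile ketone is best carried on as a concentrated solution.

**Step 3**
Reactants: 5 (3R)-3-ethenyl-3-methylcyclopentan-1-one
Product: 6 (3R)-3-(hydroxymethyl)-3-methylcyclopentan-1-ol (both C1 epimers)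
Conditions: O3, CH2Cl2/MeOH, −78 °C; then NaBH4, −78 °C → rt
Reagents that add atoms: ozone [O-][O+]=O
Why: Ozonolysis cleaves the only alkene, and the borohydride work-up reduces the ozonide to the primary alcohol and the ketone to the carbinol, which avoids a ketone protecting group; the carbinol epimers converge at step 5.

**Step 4**
Reactants: 6 (3R)-3-(hydroxymethyl)-3-methylcyclopentan-1-ol
Product: 7 (3R)-3-methyl-3-({[tri(propan-2-yl)silyl]oxy}methyl)cyclopentan-1-ol (both C1 epimers)
Conditions: iPr3SiCl, imidazole, DMF, 0 °C → rt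
Reagents that add atoms: chlorotri(propan-2-yl)silane CC(C)[Si](Cl)(C(C)C)C(C)C
Why: Silylation with a bulky chlorosilane is selective for the primary over the secondary hydroxyl. The triisopropylsilyl group is chosen because it is large (facial control in step 8), stable to base and Lewis acid, and transparent above 300 nm.

**Step 5**
Reactants: 7 (3R)-3-methyl-3-({[tri(propan-2-yl)silyl]oxy}methyl)cyclopentan-1-ol
Product: 8 (3R)-3-methyl-3-({[tri(propan-2-yl)silyl]oxy}methyl)cyclopentan-1-one
Conditions: Dess–Martin periodinane, pyridine, CH2Cl2, rt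
Reagents that add atoms: none
Why: Dess–Martin oxidation of the secondary alcohol under neutral conditions that leave the silyl ether intact.

**Step 6**
Reactants: 8 (3R)-3-methyl-3-({[tri(propan-2-yl)silyl]oxy}methyl)cyclopentan-1-one
Product: 9 trimethyl{[(4R)-4-methyl-4-({[tri(propan-2-yl)silyl]oxy}methyl)cyclopent-1-en-1-yl]oxy}silane
Conditions: LiN(iPr)2, Me3SiCl, THF, −78 °C (internal quench); Et3N, pentane
Reagents that add atoms: chlorotrimethylsilane C[Si](C)(C)Cl
Why: Kinetic deprotonation occurs at the less hindered α-methylene remote from the quaternary carbon and the enolate is silylated on oxygen as it forms. A regioisomeric enol ether cannot desaturate in step 7, because its β-carbon is quaternary, and would only revert to 8.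

**Step 7**
Reactants: 9 trimethyl{[(4R)-4-methyl-4-({[tri(propan-2-yl)silyl]oxy}methyl)cyclopent-1-en-1-yl]oxy}silane
Product: 10 (4S)-4-methyl-4-({[tri(propan-2-yl)silyl]oxy}methyl)cyclopent-2-en-1-one
Conditions: Pd(OAc)2 (10 mol %), O2 (1 atm), DMSO, rt
Reagents that add atoms: none
Why: Saegusa–Ito oxidation: the enol ether transmetalates to divalent palladium, β-hydride elimination from the adjacent ring CH2 releases the enone and O2 reoxidises the metal; C11 is untouched.

**Step 8**
Reactants: 10 (4S)-4-methyl-4-({[tri(propan-2-yl)silyl]oxy}methyl)cyclopent-2-en-1-one; 11 (4-bromobut-1-yn-1-yl)trimethylsilane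
Product: 13 trimethyl{[(3S,4S)-4-methyl-4-({[tri(propan-2-yl)silyl]oxy}methyl)-3-[4-(trimethylsilyl)but-3-yn-1-yl]cyclopent-1-en-1-yl]oxy}silane, via Grignard reagent 12 (not isolated)
Conditions: 11, Mg, THF, rt; then CuBr·SMe2 (20 mol %), Me3SiCl, 10, THF, −78 → −40 °C; Et3N
Reagents that add atoms: chlorotrimethylsilane C[Si](C)(C)Cl
Why: Copper-catalysed conjugate addition of the Grignard reagent, accelerated and terminated by the chlorosilane, delivers the homopropargyl group to the β-carbon anti to the larger silyloxymethyl substituent on the adjacent quaternary carbon, which sets C1 trans to C1'. O-Silylation freezes the enolate, so the position of the enol double bond (C8–C9) is preserved.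

**Step 9**
Reactants: 13 trimethyl{[(3S,4S)-4-methyl-4-({[tri(propan-2-yl)silyl]oxy}methyl)-3-[4-(trimethylsilyl)but-3-yn-1-yl]cyclopent-1-en-1-yl]oxy}silane
Product: 15 (3S,4S)-4-methyl-2-(trifluoroacetyl)-4-({[tri(propan-2-yl)silyl]oxy}methyl)-3-[4-(trimethylsilyl)but-3-yn-1-yl]cyclopentan-1-one (enolised diketone), via lithium enolate 14 (not isolated)
Conditions: MeLi, THF, 0 °C; then CF3CO2CH2CF3, −78 °C; aq. NH4Cl
Reagents that add atoms: 2,2,2-trifluoroethyl trifluoroacetate FC(F)(F)COC(=O)C(F)(F)F
Why: Methyllithium cleaves the Si–O bond to the regiodefined lithium enolate, which is C-acylated by the trifluoroacetate (Claisen-type acylation) at C9 only; the enolised diketone is the activated substrate for diazo transfer.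

**Step 10**
Reactants: 15 (3S,4S)-4-methyl-2-(trifluoroacetyl)-4-({[tri(propan-2-yl)silyl]oxy}methyl)-3-[4-(trimethylsilyl)but-3-yn-1-yl]cyclopentan-1-one
Product: 16 (3R,4S)-2-diazo-4-methyl-4-({[tri(propan-2-yl)silyl]oxy}methyl)-3-[4-(trimethylsilyl)but-3-yn-1-yl]cyclopentan-1-one
Conditions: MeSO2N3, Et3N, H2O (1 equiv), MeCN, rt
Reagents that add atoms: methanesulfonyl azide CS(=O)(=O)N=[N+]=[N-]
Why: Regitz-type diazo transfer with loss of the activating acyl group (detrifluoroacetylative diazo transfer): the diketone enolate adds to the sulfonyl azide and the adduct fragments to the α-diazoketone and the N-sulfonyl trifluoroacetamide, so the diazo group ends up on C9 only.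

**Step 11**
Reactants: 16 (3R,4S)-2-diazo-4-methyl-4-({[tri(propan-2-yl)silyl]oxy}methyl)-3-[4-(trimethylsilyl)but-3-yn-1-yl]cyclopentan-1-one
Product: 20 methyl (1R,2S,3S)-2-(but-3-yn-1-yl)-3-methyl-3-({[tri(propan-2-yl)silyl]oxy}methyl)cyclobutane-1-carboxylate, via ketene 17 (not isolated), via cis ester 18 (not isolated), via trans ester 19 (not isolated)
Conditions: hν (medium-pressure Hg lamp, Pyrex, >300 nm), degassed MeOH, 0–20 °C; then NaOMe, 20 → 60 °C; aq. NH4Cl
Reagents that add atoms: methanol CO
Why: Photochemical Wolff rearrangement: excitation of the s-cis-locked α-diazoketone expels N2 while the ring CH2 (C10) migrates from the carbonyl carbon (C8) to the diazo carbon (C9), so the cyclobutane arises by a 1,2-shift (a ring contraction, to which no cyclisation mode applies) and C8 leaves the ring as ketene 17. Methanol adds to the ketene and the ester enol is protonated at C9, which should give both esters 18 and 19. The closest known reaction type is the photolytic contraction of 2-diazocycloalkanones to cycloalkanecarboxylic esters. C1 and C11 are neither origin nor terminus of the migration, so their configurations carry over from 16. C9 is the one new stereocentre and is set under thermodynamic control when methoxide reversibly enolises the ester: in the 1R isomer the ester is trans to the C1 chain and all three larger ring substituents can sit pseudo-equatorially. The same methoxide cleaves the alkynyl C–Si bond, so the terminal alkyne needed in step 13 is released in the same flask. Regioselectivity is secured beforehand, since steps 8–10 place the diazo group on C9 and C10 is the only other substituent of the carbonyl carbon that can migrate. Chemoselectivity against carbene 1,2-hydride shift and O–H insertion rests on the locked s-cis geometry and direct irradiation in a nucleophilic solvent; the silyl ether and the alkynylsilane do not absorb above 300 nm.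

**Step 12**
Reactants: 20 methyl (1R,2S,3S)-2-(but-3-yn-1-yl)-3-methyl-3-({[tri(propan-2-yl)silyl]oxy}methyl)cyclobutane-1-carboxylate
Product: 21 [(1R,2S,3S)-2-(but-3-yn-1-yl)-3-methyl-3-({[tri(propan-2-yl)silyl]oxy}methyl)cyclobutyl]methanol
Conditions: iBu2AlH, CH2Cl2, −78 → 0 °C; aq. KNaC4H4O6
Reagents that add atoms: none
Why: Hydride reduction of the ester to the primary alcohol; the terminal alkyne and the silyl ether are inert at low temperature.

**Step 13**
Reactants: 21 [(1R,2S,3S)-2-(but-3-yn-1-yl)-3-methyl-3-({[tri(propan-2-yl)silyl]oxy}methyl)cyclobutyl]methanol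
Product: 23 [(1R,2S,3S)-2-[(3E)-4-iodo-3-methylbut-3-en-1-yl]-3-methyl-3-({[tri(propan-2-yl)silyl]oxy}methyl)cyclobutyl]methanol, via alkenylalane 22 (not isolated)
Conditions: AlMe3 (3 equiv), Cp2ZrCl2 (25 mol %), CH2Cl2, 0 °C → rt; then [I][I] in THF, −30 → 0 °C; aq. KNaC4H4O6, aq. Na2S2O3
Reagents that add atoms: trimethylaluminium C[Al](C)C; iodine [I][I]
Why: Zirconium-catalysed methylalumination (Negishi carboalumination) adds methyl and aluminium syn across the terminal alkyne with methyl on the internal carbon, and iodinolysis with retention fixes the E-alkenyl iodide. The hydroxyl is carried as its aluminium alkoxide by the excess AlMe3.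

**Step 14**
Reactants: 23 [(1R,2S,3S)-2-[(3E)-4-iodo-3-methylbut-3-en-1-yl]-3-methyl-3-({[tri(propan-2-yl)silyl]oxy}methyl)cyclobutyl]methanol
Product: 24 (1R,2S,3S)-2-[(3E)-4-iodo-3-methylbut-3-en-1-yl]-3-methyl-3-({[tri(propan-2-yl)silyl]oxy}methyl)cyclobutane-1-carbaldehyde
Conditions: Dess–Martin periodinane, pyridine, CH2Cl2, 0 °C → rt
Reagents that add atoms: none
Why: Dess–Martin oxidation to the aldehyde; the trans relation at C9 is the stable one, so enolisation cannot harm it.

**Step 15**
Reactants: 24 (1R,2S,3S)-2-[(3E)-4-iodo-3-methylbut-3-en-1-yl]-3-methyl-3-({[tri(propan-2-yl)silyl]oxy}methyl)cyclobutane-1-carbaldehyde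
Product: 25 1-[(1R,2S,3S)-2-[(3E)-4-iodo-3-methylbut-3-en-1-yl]-3-methyl-3-({[tri(propan-2-yl)silyl]oxy}methyl)cyclobutyl]prop-2-en-1-ol (both carbinol epimers)
Conditions: CH2=CHMgBr, THF, −78 °C; aq. NH4Cl
Reagents that add atoms: vinylmagnesium bromide C=C[Mg]Br
Why: 1,2-Addition of the vinyl Grignard reagent to the aldehyde at low temperature, where iodine–magnesium exchange at the alkenyl iodide does not compete; the new carbinol centre is destroyed in step 17, so both epimers are used.

**Step 16**
Reactants: 25 1-[(1R,2S,3S)-2-[(3E)-4-iodo-3-methylbut-3-en-1-yl]-3-methyl-3-({[tri(propan-2-yl)silyl]oxy}methyl)cyclobutyl]prop-2-en-1-ol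
Product: 27 (1S,4E,9R,11S)-4,11-dimethyl-11-({[tri(propan-2-yl)silyl]oxy}methyl)bicyclo[7.2.0]undec-4-en-8-ol (both C8 epimers), via alkylborane 26 (not isolated)
Conditions: 9-BBN (2.5 equiv), THF, rt; then slow addition to PdCl2(dppf) (15 mol %), AsPh3, Cs2CO3, DMF/THF/H2O, 50 °C, ca. 2 mM
Reagents that add atoms: none
Why: 9-BBN hydroborates only the monosubstituted vinyl group, at its terminus; the alkylborane then undergoes intramolecular B-alkyl Suzuki–Miyaura coupling (oxidative addition of zerovalent palladium to the C–I bond, base-assisted transmetalation, reductive elimination) with retention of the alkene geometry. The nine-membered ring closes by C5–C6 bond formation under high dilution; excess borane allows for O-borylation of the free hydroxyl, which the aqueous base reverses.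

**Step 17**
Reactants: 27 (1S,4E,9R,11S)-4,11-dimethyl-11-({[tri(propan-2-yl)silyl]oxy}methyl)bicyclo[7.2.0]undec-4-en-8-ol
Product: 28 (1S,4E,9R,11S)-4,11-dimethyl-11-({[tri(propan-2-yl)silyl]oxy}methyl)bicyclo[7.2.0]undec-4-en-8-one
Conditions: Dess–Martin periodinane, pyridine, CH2Cl2, rt
Reagents that add atoms: none
Why: Dess–Martin oxidation merges the carbinol epimers into the C8 ketone; C9 should stay trans-fused, the more stable arrangement.

**Step 18**
Reactants: 28 (1S,4E,9R,11S)-4,11-dimethyl-11-({[tri(propan-2-yl)silyl]oxy}methyl)bicyclo[7.2.0]undec-4-en-8-one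
Product: 29 {[(1S,4E,9R,11S)-4,11-dimethyl-8-methylidenebicyclo[7.2.0]undec-4-en-11-yl]methoxy}tri(propan-2-yl)silane
Conditions: Ph3PCH3Br, KOtBu, toluene, 20 → 80 °C
Reagents that add atoms: methyltriphenylphosphonium bromide C[P+](c1ccccc1)(c1ccccc1)c1ccccc1.[Br-]
Why: Wittig methylenation of the ketone, a transformation known for the parent 4/9-bicyclic ketone; should C9 enolise under the basic conditions, reprotonation favours the trans ring fusion.

**Step 19**
Reactants: 29 {[(1S,4E,9R,11S)-4,11-dimethyl-8-methylidenebicyclo[7.2.0]undec-4-en-11-yl]methoxy}tri(propan-2-yl)silane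
Product: 30 {[(1S,4S,5S,9R,11S)-4,5-epoxy-4,11-dimethyl-8-methylidenebicyclo[7.2.0]undecan-11-yl]methoxy}tri(propan-2-yl)silane
Conditions: mCPBA (1.05 equiv), NaHCO3, CH2Cl2, −20 → 0 °C
Reagents that add atoms: 3-chloroperoxybenzoic acid OOC(=O)c1cccc(Cl)c1
Why: Prilezhaev epoxidation is stereospecific (trans-epoxide from the E-alkene) and chemoselective for the strained trisubstituted ring alkene over the 1,1-disubstituted methylene. Facial selectivity follows the conformational bias of the (E)-cyclononene, which turns one alkene face towards the ring interior; by analogy with β-caryophyllene the exposed face leads to the 4S,5S epoxide.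

**Step 20**
Reactants: 30 {[(1S,4S,5S,9R,11S)-4,5-epoxy-4,11-dimethyl-8-methylidenebicyclo[7.2.0]undecan-11-yl]methoxy}tri(propan-2-yl)silane
Product: 31 [(1S,4S,5S,9R,11S)-4,5-epoxy-4,11-dimethyl-8-methylidenebicyclo[7.2.0]undecan-11-yl]methanol
Conditions: Bu4NF, THF, rt → 45 °C; aq. NH4Cl
Reagents that add atoms: none
Why: Fluoride-mediated desilylation; the epoxide and the alkene are inert to Bu4NF.

**Step 21**
Reactants: 31 [(1S,4S,5S,9R,11S)-4,5-epoxy-4,11-dimethyl-8-methylidenebicyclo[7.2.0]undecan-11-yl]methanol
Product: 32 (1S,4S,5S,9R,11S)-4,5-epoxy-4,11-dimethyl-8-methylidenebicyclo[7.2.0]undecane-11-carbaldehyde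
Conditions: Dess–Martin periodinane, pyridine, CH2Cl2, 0 °C → rt
Reagents that add atoms: none
Why: Buffered Dess–Martin oxidation gives the non-enolisable neopentyl aldehyde without acid that could open the epoxide.

**Step 22**
Reactants: 33 ethyl (2E)-2-methylbut-2-enoate
Product: 34 [(1-ethoxy-2-methylbuta-1,3-dien-1-yl)oxy]trimethylsilane
Conditions: LiN(iPr)2, DMPU, THF, −78 °C; Me3SiCl; distillation
Reagents that add atoms: chlorotrimethylsilane C[Si](C)(C)Cl
Why: γ-Deprotonation of the enoate by the amide base and O-silylation give the silyl dienolate (a vinylogous silyl ketene acetal), used as a mixture of acetal isomers.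

**Step 23**
Reactants: 32 (1S,4S,5S,9R,11S)-4,5-epoxy-4,11-dimethyl-8-methylidenebicyclo[7.2.0]undecane-11-carbaldehyde; 34 [(1-ethoxy-2-methylbuta-1,3-dien-1-yl)oxy]trimethylsilane
Product: 36 (6S)-6-[(1S,4S,5S,9R,11S)-4,5-epoxy-4,11-dimethyl-8-methylidenebicyclo[7.2.0]undecan-11-yl]-3-methyl-5,6-dihydro-2H-pyran-2-one, via copper aldolate 35 (not isolated)
Conditions: Cu(OTf)2 (10 mol %), Tol-BINAP (11 mol %), Bu4N[Ph3SiF2] (20 mol %), THF, rt
Reagents that add atoms: none
Why: Catalytic asymmetric vinylogous Mukaiyama aldol reaction: fluoride-induced silicon-to-copper transmetalation gives a chiral monovalent copper dienolate that attacks the aldehyde through its γ-carbon, and the copper alkoxide 35 closes onto the Z-configured ester to form the lactone, releasing the ethoxide that turns the cycle over. The Tol-BINAP antipode is selected for Si-face attack, which gives 6S (C1'); the lactone ring guarantees the Z geometry.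

**Step 24**
Reactants: 36 (6S)-6-[(1S,4S,5S,9R,11S)-4,5-epoxy-4,11-dimethyl-8-methylidenebicyclo[7.2.0]undecan-11-yl]-3-methyl-5,6-dihydro-2H-pyran-2-one
Product: 37 (2Z,5S)-5-[(1S,4S,5S,9R,11S)-4,5-epoxy-4,11-dimethyl-8-methylidenebicyclo[7.2.0]undecan-11-yl]-2-methylpent-2-ene-1,5-diol
Conditions: iBu2AlH (4 equiv), CH2Cl2, −78 → −20 °C; aq. KNaC4H4O6
Reagents that add atoms: none
Why: 1,2-Reduction of the unsaturated lactone through the lactol aluminate to the diol; the alkene geometry is retained as Z, and the low temperature protects the trisubstituted epoxide from hydride opening.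

**Step 25**
Reactants: 37 (2Z,5S)-5-[(1S,4S,5S,9R,11S)-4,5-epoxy-4,11-dimethyl-8-methylidenebicyclo[7.2.0]undecan-11-yl]-2-methylpent-2-ene-1,5-diol
Product: 38 (2Z,5S)-5-[(1S,4S,5S,9R,11S)-4,5-epoxy-4,11-dimethyl-8-methylidenebicyclo[7.2.0]undecan-11-yl]-2-methylpent-2-ene-1,5-diyl diacetate
Conditions: Ac2O, pyridine, DMAP (cat.), CH2Cl2, rt
Reagents that add atoms: acetic anhydride CC(=O)OC(C)=O
Why: DMAP-catalysed acylation of both hydroxyls, including the hindered C1' carbinol; the basic medium leaves the epoxide and the exocyclic alkene untouched.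

## Compound list

1 | ethynyltrimethylsilane | C#C[Si](C)(C)C | starting material
2 | 3-methylcyclopent-2-en-1-one | CC1=CC(=O)CC1 | starting material
3 | bis(2-methylpropyl)[1-(trimethylsilyl)ethenyl]alumane | C=C([Si](C)(C)C)[Al](CC(C)C)CC(C)C | intermediate
4 | (3R)-3-methyl-3-[1-(trimethylsilyl)ethenyl]cyclopentan-1-one | O=C1CC[C@@](C)(C(=C)[Si](C)(C)C)C1 | intermediate
5 | (3R)-3-ethenyl-3-methylcyclopentan-1-one | O=C1CC[C@@](C)(C=C)C1 | intermediate
6 | (3R)-3-(hydroxymethyl)-3-methylcyclopentan-1-ol, both C1 epimers | OC1CC[C@@](C)(CO)C1 | intermediate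
7 | (3R)-3-methyl-3-({[tri(propan-2-yl)silyl]oxy}methyl)cyclopentan-1-ol, both C1 epimers | OC1CC[C@@](C)(CO[Si](C(C)C)(C(C)C)C(C)C)C1 | intermediate
8 | (3R)-3-methyl-3-({[tri(propan-2-yl)silyl]oxy}methyl)cyclopentan-1-one | O=C1CC[C@@](C)(CO[Si](C(C)C)(C(C)C)C(C)C)C1 | intermediate
9 | trimethyl{[(4R)-4-methyl-4-({[tri(propan-2-yl)silyl]oxy}methyl)cyclopent-1-en-1-yl]oxy}silane | C[Si](C)(C)OC1=CC[C@@](C)(CO[Si](C(C)C)(C(C)C)C(C)C)C1 | intermediate
10 | (4S)-4-methyl-4-({[tri(propan-2-yl)silyl]oxy}methyl)cyclopent-2-en-1-one | O=C1C=C[C@@](C)(CO[Si](C(C)C)(C(C)C)C(C)C)C1 | intermediate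
11 | (4-bromobut-1-yn-1-yl)trimethylsilane | C[Si](C)(C)C#CCCBr | starting material
12 | bromo[4-(trimethylsilyl)but-3-yn-1-yl]magnesium | C[Si](C)(C)C#CCC[Mg]Br | intermediate
13 | trimethyl{[(3S,4S)-4-methyl-4-({[tri(propan-2-yl)silyl]oxy}methyl)-3-[4-(trimethylsilyl)but-3-yn-1-yl]cyclopent-1-en-1-yl]oxy}silane | C[Si](C)(C)OC1=C[C@H](CCC#C[Si](C)(C)C)[C@@](C)(CO[Si](C(C)C)(C(C)C)C(C)C)C1 | intermediate
14 | lithium (3S,4S)-4-methyl-4-({[tri(propan-2-yl)silyl]oxy}methyl)-3-[4-(trimethylsilyl)but-3-yn-1-yl]cyclopent-1-en-1-olate | [Li]OC1=C[C@H](CCC#C[Si](C)(C)C)[C@@](C)(CO[Si](C(C)C)(C(C)C)C(C)C)C1 | intermediate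
15 | (3S,4S)-4-methyl-2-(trifluoroacetyl)-4-({[tri(propan-2-yl)silyl]oxy}methyl)-3-[4-(trimethylsilyl)but-3-yn-1-yl]cyclopentan-1-one, enolised at C2 | O=C1C(C(=O)C(F)(F)F)[C@H](CCC#C[Si](C)(C)C)[C@@](C)(CO[Si](C(C)C)(C(C)C)C(C)C)C1 | intermediate
16 | (3R,4S)-2-diazo-4-methyl-4-({[tri(propan-2-yl)silyl]oxy}methyl)-3-[4-(trimethylsilyl)but-3-yn-1-yl]cyclopentan-1-one | O=C1C(=[N+]=[N-])[C@H](CCC#C[Si](C)(C)C)[C@@](C)(CO[Si](C(C)C)(C(C)C)C(C)C)C1 | intermediate
17 | ketene: 3-methyl-3-({[tri(propan-2-yl)silyl]oxy}methyl)-2-[4-(trimethylsilyl)but-3-yn-1-yl]cyclobutylidenemethanone, C1 and C11 configured as in 16 | C[Si](C)(C)C#CCC[C@H]1C(=C=O)C[C@]1(C)CO[Si](C(C)C)(C(C)C)C(C)C | intermediate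
18 | methyl (1S,2S,3S)-3-methyl-3-({[tri(propan-2-yl)silyl]oxy}methyl)-2-[4-(trimethylsilyl)but-3-yn-1-yl]cyclobutane-1-carboxylate (cis ester) | C[Si](C)(C)C#CCC[C@H]1[C@@H](C(=O)OC)C[C@]1(C)CO[Si](C(C)C)(C(C)C)C(C)C | intermediate
19 | methyl (1R,2S,3S)-3-methyl-3-({[tri(propan-2-yl)silyl]oxy}methyl)-2-[4-(trimethylsilyl)but-3-yn-1-yl]cyclobutane-1-carboxylate (trans ester) | C[Si](C)(C)C#CCC[C@H]1[C@H](C(=O)OC)C[C@]1(C)CO[Si](C(C)C)(C(C)C)C(C)C | intermediate
20 | methyl (1R,2S,3S)-2-(but-3-yn-1-yl)-3-methyl-3-({[tri(propan-2-yl)silyl]oxy}methyl)cyclobutane-1-carboxylate | C#CCC[C@H]1[C@H](C(=O)OC)C[C@]1(C)CO[Si](C(C)C)(C(C)C)C(C)C | intermediate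
21 | [(1R,2S,3S)-2-(but-3-yn-1-yl)-3-methyl-3-({[tri(propan-2-yl)silyl]oxy}methyl)cyclobutyl]methanol | C#CCC[C@H]1[C@H](CO)C[C@]1(C)CO[Si](C(C)C)(C(C)C)C(C)C | intermediate
22 | (E)-alkenyl(dimethyl)alane from 21, hydroxyl as dimethylaluminium alkoxide | C[Al](C)/C=C(\C)CC[C@H]1[C@H](CO[Al](C)C)C[C@]1(C)CO[Si](C(C)C)(C(C)C)C(C)C | intermediate
23 | [(1R,2S,3S)-2-[(3E)-4-iodo-3-methylbut-3-en-1-yl]-3-methyl-3-({[tri(propan-2-yl)silyl]oxy}methyl)cyclobutyl]methanol | I/C=C(\C)CC[C@H]1[C@H](CO)C[C@]1(C)CO[Si](C(C)C)(C(C)C)C(C)C | intermediate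
24 | (1R,2S,3S)-2-[(3E)-4-iodo-3-methylbut-3-en-1-yl]-3-methyl-3-({[tri(propan-2-yl)silyl]oxy}methyl)cyclobutane-1-carbaldehyde | I/C=C(\C)CC[C@H]1[C@H](C=O)C[C@]1(C)CO[Si](C(C)C)(C(C)C)C(C)C | intermediate
25 | 1-[(1R,2S,3S)-2-[(3E)-4-iodo-3-methylbut-3-en-1-yl]-3-methyl-3-({[tri(propan-2-yl)silyl]oxy}methyl)cyclobutyl]prop-2-en-1-ol, both carbinol epimers | I/C=C(\C)CC[C@H]1[C@H](C(O)C=C)C[C@]1(C)CO[Si](C(C)C)(C(C)C)C(C)C | intermediate
26 | B-alkyl-9-borabicyclo[3.3.1]nonane from 25 (boron on C6) | I/C=C(\C)CC[C@H]1[C@H](C(O)CCB2C3CCCC2CCC3)C[C@]1(C)CO[Si](C(C)C)(C(C)C)C(C)C | intermediate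
27 | (1S,4E,9R,11S)-4,11-dimethyl-11-({[tri(propan-2-yl)silyl]oxy}methyl)bicyclo[7.2.0]undec-4-en-8-ol, both C8 epimers | OC1CC/C=C(\C)CC[C@H]2[C@H]1C[C@]2(C)CO[Si](C(C)C)(C(C)C)C(C)C | intermediate
28 | (1S,4E,9R,11S)-4,11-dimethyl-11-({[tri(propan-2-yl)silyl]oxy}methyl)bicyclo[7.2.0]undec-4-en-8-one | O=C1CC/C=C(\C)CC[C@H]2[C@H]1C[C@]2(C)CO[Si](C(C)C)(C(C)C)C(C)C | intermediate
29 | {[(1S,4E,9R,11S)-4,11-dimethyl-8-methylidenebicyclo[7.2.0]undec-4-en-11-yl]methoxy}tri(propan-2-yl)silane | C=C1CC/C=C(\C)CC[C@H]2[C@H]1C[C@]2(C)CO[Si](C(C)C)(C(C)C)C(C)C | intermediate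
30 | {[(1S,4S,5S,9R,11S)-4,5-epoxy-4,11-dimethyl-8-methylidenebicyclo[7.2.0]undecan-11-yl]methoxy}tri(propan-2-yl)silane | C=C1CC[C@@H]2O[C@@]2(C)CC[C@H]2[C@H]1C[C@]2(C)CO[Si](C(C)C)(C(C)C)C(C)C | intermediate
31 | [(1S,4S,5S,9R,11S)-4,5-epoxy-4,11-dimethyl-8-methylidenebicyclo[7.2.0]undecan-11-yl]methanol | C=C1CC[C@@H]2O[C@@]2(C)CC[C@H]2[C@H]1C[C@]2(C)CO | intermediate
32 | (1S,4S,5S,9R,11S)-4,5-epoxy-4,11-dimethyl-8-methylidenebicyclo[7.2.0]undecane-11-carbaldehyde | C=C1CC[C@@H]2O[C@@]2(C)CC[C@H]2[C@H]1C[C@]2(C)C=O | intermediate
33 | ethyl (2E)-2-methylbut-2-enoate | C/C=C(\C)C(=O)OCC | starting material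
34 | [(1-ethoxy-2-methylbuta-1,3-dien-1-yl)oxy]trimethylsilane, acetal isomers | CCOC(O[Si](C)(C)C)=C(C)C=C | intermediate
35 | copper alkoxide of ethyl (2Z,5S)-5-hydroxy-2-methyl-5-(core)pent-2-enoate, phosphine ligand omitted | C=C1CC[C@@H]2O[C@@]2(C)CC[C@H]2[C@H]1C[C@]2(C)[C@H](C/C=C(/C)C(=O)OCC)O[Cu] | intermediate
36 | (6S)-6-[(1S,4S,5S,9R,11S)-4,5-epoxy-4,11-dimethyl-8-methylidenebicyclo[7.2.0]undecan-11-yl]-3-methyl-5,6-dihydro-2H-pyran-2-one | C=C1CC[C@@H]2O[C@@]2(C)CC[C@H]2[C@H]1C[C@]2(C)[C@@H]1CC=C(C)C(=O)O1 | intermediate
37 | (2Z,5S)-5-[(1S,4S,5S,9R,11S)-4,5-epoxy-4,11-dimethyl-8-methylidenebicyclo[7.2.0]undecan-11-yl]-2-methylpent-2-ene-1,5-diol | C=C1CC[C@@H]2O[C@@]2(C)CC[C@H]2[C@H]1C[C@]2(C)[C@H](C/C=C(/C)CO)O | intermediate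
38 | (2Z,5S)-5-[(1S,4S,5S,9R,11S)-4,5-epoxy-4,11-dimethyl-8-methylidenebicyclo[7.2.0]undecan-11-yl]-2-methylpent-2-ene-1,5-diyl diacetate | C=C1CC[C@@H]2O[C@@]2(C)CC[C@H]2[C@H]1C[C@]2(C)[C@H](C/C=C(/C)COC(C)=O)OC(C)=O | target

## Step count and least certain steps

Total step count: 25. Longest linear sequence: 24 steps (steps 1–21 and 23–25, from 2); step 22 is a one-step side branch.

**Step 11 (key step).** The most likely failure is incomplete equilibration at C9: enolisation of a cyclobutane ester places a trigonal carbon in the four-membered ring and is slow, so kinetic protonation may leave cis material. Carbene-type side reactions may also lower the mass balance. Fallback (from 16, rejoining at 24): irradiate 16 in methanol as before but treat the photolysate only with K2CO3 at room temperature. This removes the alkynyl silyl group and should give the C9-epimeric alkynyl ester F1. The mixture is carried through the reactions of steps 12–14: iBu2AlH gives the epimeric alcohol F2, carboalumination–iodination gives the epimeric alkenyl iodide alcohol F3, and Dess–Martin oxidation gives the epimeric aldehyde F4. F4 is then equilibrated with DBU in CH2Cl2; an aldehyde on the cyclobutane enolises far more readily than the ester, and its trans isomer is 24.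

**Step 23.** Addition to a neopentyl aldehyde may be slow, and the facial preference of the catalyst may be opposed by the substrate, so that C1' forms with poor selectivity or α-attack of the dienolate intervenes. Fallback (from 32, rejoining at 36): Brown allylation of 32 with the B-allyldiisopinocampheylborane antipode that attacks the Si face should give the homoallylic alcohol F5 under reagent control. Acylation with methacryloyl chloride (Et3N, DMAP) gives the methacrylate F6. Ring-closing metathesis with the second-generation Grubbs catalyst closes the same dihydropyranone 36 with loss of ethene; the 1,1-disubstituted ring methylene is a poor metathesis partner.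

**Step 16.** Intermolecular coupling, protodeboronation or β-hydride elimination may outrun closure of the strained nine-membered ring. Fallback (from 24, rejoining at 28): close the ring at C6–C7 by Tsuji–Trost allylic alkylation instead.
- Lithiated methyl phenyl sulfone adds to 24 to give the β-hydroxy sulfone F7, and Dess–Martin oxidation gives the β-keto sulfone F8.
- Stille coupling with Bu3SnCH2OH (Pd(PPh3)4) converts the alkenyl iodide into the E-allylic alcohol F9, and ClCO2Me/pyridine gives the allylic carbonate F10.
- Pd(PPh3)4 (zerovalent palladium) under high dilution ionises the carbonate, and the keto sulfone carbanion attacks the less substituted allyl terminus C6 to give the cyclic keto sulfone F11.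
- SmI2 desulfonylates F11 to 28.

**Step 8.** Facial discrimination between methyl and silyloxymethyl on the adjacent quaternary carbon may be poor, giving C1 epimers. Fallback (from 10 and 12, rejoining at 13): replace substrate control by double stereodifferentiation. Transmetalation of 12 with ZnCl2 gives the diorganozinc F12, which is added to 10 under copper catalysis (Cu(OTf)2 with a binaphthol-derived phosphoramidite whose sense of induction matches the anti addition). Trapping of the zinc enolate with Me3SiOTf/Et3N gives 13.

**Step 19.** Facial selectivity may erode if the conformer population of 29 differs from that of the parent diene, and over-oxidation at the methylene may compete. Fallback (from 29, rejoining at 30): Shi epoxidation with the enantiomer of the fructose-derived ketone catalyst matched to the 4S,5S epoxide (2KHSO5·KHSO4·K2SO4, K2CO3, MeCN/dimethoxymethane/H2O, 0 °C). The chiral dioxirane imposes reagent control on the E-trisubstituted alkene and reacts poorly with 1,1-disubstituted alkenes; no new compound arises (F0).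

## Further compounds

F1 | step 11 | methyl (2S,3S)-2-(but-3-yn-1-yl)-3-methyl-3-({[tri(propan-2-yl)silyl]oxy}methyl)cyclobutane-1-carboxylate, both C1 epimers | C#CCC[C@H]1C(C(=O)OC)C[C@]1(C)CO[Si](C(C)C)(C(C)C)C(C)C
F2 | step 11 | [(2S,3S)-2-(but-3-yn-1-yl)-3-methyl-3-({[tri(propan-2-yl)silyl]oxy}methyl)cyclobutyl]methanol, both C1 epimers | C#CCC[C@H]1C(CO)C[C@]1(C)CO[Si](C(C)C)(C(C)C)C(C)C
F3 | step 11 | [(2S,3S)-2-[(3E)-4-iodo-3-methylbut-3-en-1-yl]-3-methyl-3-({[tri(propan-2-yl)silyl]oxy}methyl)cyclobutyl]methanol, both C1 epimers | I/C=C(\C)CC[C@H]1C(CO)C[C@]1(C)CO[Si](C(C)C)(C(C)C)C(C)C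
F4 | step 11 | (2S,3S)-2-[(3E)-4-iodo-3-methylbut-3-en-1-yl]-3-methyl-3-({[tri(propan-2-yl)silyl]oxy}methyl)cyclobutane-1-carbaldehyde, both C1 epimers | I/C=C(\C)CC[C@H]1C(C=O)C[C@]1(C)CO[Si](C(C)C)(C(C)C)C(C)C
F5 | step 23 | (1S)-1-[(1S,4S,5S,9R,11S)-4,5-epoxy-4,11-dimethyl-8-methylidenebicyclo[7.2.0]undecan-11-yl]but-3-en-1-ol | C=C1CC[C@@H]2O[C@@]2(C)CC[C@H]2[C@H]1C[C@]2(C)[C@H](CC=C)O
F6 | step 23 | (1S)-1-[(1S,4S,5S,9R,11S)-4,5-epoxy-4,11-dimethyl-8-methylidenebicyclo[7.2.0]undecan-11-yl]but-3-en-1-yl 2-methylprop-2-enoate | C=C1CC[C@@H]2O[C@@]2(C)CC[C@H]2[C@H]1C[C@]2(C)[C@H](CC=C)OC(=O)C(C)=C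
F7 | step 16 | 2-(benzenesulfonyl)-1-[(1R,2S,3S)-2-[(3E)-4-iodo-3-methylbut-3-en-1-yl]-3-methyl-3-({[tri(propan-2-yl)silyl]oxy}methyl)cyclobutyl]ethan-1-ol, both carbinol epimers | I/C=C(\C)CC[C@H]1[C@H](C(O)CS(=O)(=O)c2ccccc2)C[C@]1(C)CO[Si](C(C)C)(C(C)C)C(C)C
F8 | step 16 | 2-(benzenesulfonyl)-1-[(1R,2S,3S)-2-[(3E)-4-iodo-3-methylbut-3-en-1-yl]-3-methyl-3-({[tri(propan-2-yl)silyl]oxy}methyl)cyclobutyl]ethan-1-one | I/C=C(\C)CC[C@H]1[C@H](C(=O)CS(=O)(=O)c2ccccc2)C[C@]1(C)CO[Si](C(C)C)(C(C)C)C(C)C
F9 | step 16 | 2-(benzenesulfonyl)-1-[(1R,2S,3S)-2-[(3E)-5-hydroxy-3-methylpent-3-en-1-yl]-3-methyl-3-({[tri(propan-2-yl)silyl]oxy}methyl)cyclobutyl]ethan-1-one | OC/C=C(\C)CC[C@H]1[C@H](C(=O)CS(=O)(=O)c2ccccc2)C[C@]1(C)CO[Si](C(C)C)(C(C)C)C(C)C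
F10 | step 16 | (2E)-5-[(1S,2R,4S)-2-[(benzenesulfonyl)acetyl]-4-methyl-4-({[tri(propan-2-yl)silyl]oxy}methyl)cyclobutyl]-3-methylpent-2-en-1-yl methyl carbonate | COC(=O)OC/C=C(\C)CC[C@H]1[C@H](C(=O)CS(=O)(=O)c2ccccc2)C[C@]1(C)CO[Si](C(C)C)(C(C)C)C(C)C
F11 | step 16 | (1S,4E,9R,11S)-7-(benzenesulfonyl)-4,11-dimethyl-11-({[tri(propan-2-yl)silyl]oxy}methyl)bicyclo[7.2.0]undec-4-en-8-one, both C7 epimers | O=C1C(S(=O)(=O)c3ccccc3)C/C=C(\C)CC[C@H]2[C@H]1C[C@]2(C)CO[Si](C(C)C)(C(C)C)C(C)C
F12 | step 8 | bis[4-(trimethylsilyl)but-3-yn-1-yl]zinc | C[Si](C)(C)C#CCC[Zn]CCC#C[Si](C)(C)C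
F0 | step 19 | none | none
A1 | alternative 1 | (6S)-6-[(1S,4S,5S,9R,11S)-4,5-epoxy-4,11-dimethyl-8-methylidenebicyclo[7.2.0]undecan-11-yl]-3-methyl-5,6-dihydro-2H-pyran-2-one | C=C1CC[C@@H]2O[C@@]2(C)CC[C@H]2[C@H]1C[C@]2(C)[C@@H]1CC=C(C)C(=O)O1
A2 | alternative 2 | triethyl{[(1S,4E,8S,9R,11S)-4,11-dimethyl-11-({[tri(propan-2-yl)silyl]oxy}methyl)bicyclo[7.2.0]undec-4-en-8-yl]oxy}silane | CC[Si](CC)(CC)O[C@H]1CC/C=C(\C)CC[C@H]2[C@H]1C[C@]2(C)CO[Si](C(C)C)(C(C)C)C(C)C
A3 | alternative 2 | triethyl({(1S)-1-[(1R,2S,3S)-2-[(3E)-4-iodo-3-methylbut-3-en-1-yl]-3-methyl-3-({[tri(propan-2-yl)silyl]oxy}methyl)cyclobutyl]prop-2-en-1-yl}oxy)silane | I/C=C(\C)CC[C@H]1[C@H]([C@@H](O[Si](CC)(CC)CC)C=C)C[C@]1(C)CO[Si](C(C)C)(C(C)C)C(C)C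
A4 | alternative 3 | (2R)-2-ethenyl-2-methylcyclobutan-1-one | O=C1CC[C@]1(C)C=C
A5 | alternative 3 | (2E)-3-(1-hydroxycyclopropyl)but-2-en-1-yl methyl carbonate | COC(=O)OC/C=C(\C)C1(O)CC1
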